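The quinone ring is numbered C1(=O), C2 (nonadecyl), C3–H, C4(=O), C5–H, C6–H. Everything rests on a Dötz benzannulation that assembles this ring from three components: a silyl-capped henicosyne (C2, C3), the carbene complex (CO)5Cr=C(OMe)CH=CHSiMe3 (C1, C6, C5) and one CO ligand (C4=O). Alkyne and CO insertion give a Cr(CO)3-bound dienylketene, whose 6π electrocyclisation closes the ring by forming the C4–C5 bond. The step exploits the para-dioxygenated six-membered ring carrying a single substituent: the alkyne silyl group steers nonadecyl to C2, the vinyl silyl group stabilises the carbene and migrates to oxygen, and acid removes both. (NH4)2Ce(NO3)6 then unveils the quinone.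

Key step: step 3

Remark: the target is achiral, so the route has to control regiochemistry only; all four starting materials are taken to be catalogue chemicals.

Step 1
Reactants: 1 ethynyltrimethylsilane; 2 1-bromononadecane
Product: 4 trimethyl(henicos-1-yn-1-yl)silane, via lithium trimethylsilylacetylide 3 (not isolated)
Conditions: n-BuLi, THF, −78 °C; then 2, DMPU, −78 °C to rt
Reagents that add atoms: none
Why: SN2 alkylation of a lithium acetylide by a primary bromide in THF/DMPU; the Me3Si cap blocks the second acetylenic position and is the regiocontrol element of step 3.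

Step 2
Reactants: 5 (E)-(2-bromovinyl)trimethylsilane; 6 hexacarbonylchromium Cr(CO)6
Product: 9 pentacarbonyl[(E)-1-methoxy-3-(trimethylsilyl)prop-2-en-1-ylidene]chromium, via silylvinyllithium 7 (not isolated), via lithium acylchromate 8 (not isolated)
Conditions: t-BuLi (2 equiv), Et2O, −78 °C; Cr(CO)6, Et2O, −78 to 0 °C; then Me3OBF4, CH2Cl2, 0 °C
Reagents that add atoms: trimethyloxonium tetrafluoroborate, C[O+](C)C.F[B-](F)(F)F
Why: Fischer carbene synthesis: Br/Li exchange with retention of the E geometry, addition of the vinyllithium to a CO ligand of Cr(CO)6 and O-methylation of the acylchromate by the oxonium salt.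

Step 3
Reactants: 9 pentacarbonyl[(E)-1-methoxy-3-(trimethylsilyl)prop-2-en-1-ylidene]chromium; 4 trimethyl(henicos-1-yn-1-yl)silane
Product: 13 4-methoxy-3-nonadecylphenol, via Cr(CO)3-bound dienylketene 10 (not isolated), via 6-silylcyclohexa-2,4-dienone 11 (not isolated), via bis-silyl arene 12 (not isolated)
Conditions: THF, 50 °C, Ar; air, rt; then TFA, CH2Cl2, rt
Reagents that add atoms: none
Why: Dötz benzannulation: thermal loss of CO from 9, insertion of 4 into the Cr=C bond with the bulkier Me3Si-bearing carbon placed away from the carbene carbon (so that the nonadecyl-bearing carbon C2 bonds to C1) and insertion of CO should give the Cr(CO)3-bound dienylketene 10. A thermally allowed disrotatory 6π electrocyclisation then joins the ketene carbon C4 to the silylated vinyl terminus C5 and closes the six-membered carbocycle as dienone 11; the closest known reaction type is the benzannulation of alkenyl Fischer carbene complexes with silylalkynes and of β-silylvinyl complexes with alkynes. The one new stereocentre (C5 of 11) is not controlled and need not be, because a 1,3-shift of silicon from C5 to the carbonyl oxygen (α-silyl ketone to silyl enol ether, driven by aromatisation) gives the achiral arene 12. TFA then cleaves the O–Si bond and removes the C3 silyl group by ipso-protodesilylation ortho to the phenolic oxygen, giving 13. The selectivity needed is regiochemical, nonadecyl next to the methoxy-bearing carbon, and it rests on the steric difference between Me3Si and the unbranched chain; ring closure also needs the ketene and vinyl arms cis on the central double bond, a geometry that intermediates from alkenyl (unlike aryl) complexes can reach. The β-silyl group on the vinyl unit suppresses the polymerisation to which the parent vinylcarbene complex is prone.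

Step 4
Reactants: 13 4-methoxy-3-nonadecylphenol
Product: 14 2-nonadecylcyclohexa-2,5-diene-1,4-dione (2-nonadecyl-1,4-benzoquinone, the target)
Conditions: (NH4)2Ce(NO3)6, MeCN/CH2Cl2/H2O, 0 °C
Reagents that add atoms: water, O
Why: Oxidative demethylation of a 4-methoxyphenol by (NH4)2Ce(NO3)6: two one-electron oxidations by tetravalent cerium, addition of water at the methoxy-bearing carbon C1 and loss of methanol should give the para-quinone.

Compound list
1 | ethynyltrimethylsilane | C#C[Si](C)(C)C | starting material
2 | 1-bromononadecane | CCCCCCCCCCCCCCCCCCCBr | starting material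
3 | lithium (trimethylsilyl)acetylide | [Li]C#C[Si](C)(C)C | intermediate
4 | trimethyl(henicos-1-yn-1-yl)silane | CCCCCCCCCCCCCCCCCCCC#C[Si](C)(C)C | intermediate
5 | (E)-(2-bromovinyl)trimethylsilane | C[Si](C)(C)/C=C/Br | starting material
6 | hexacarbonylchromium Cr(CO)6 | O=C=[Cr](=C=O)(=C=O)(=C=O)(=C=O)=C=O | starting material
7 | [(E)-2-(trimethylsilyl)vinyl]lithium | [Li]/C=C/[Si](C)(C)C | intermediate
8 | lithium pentacarbonyl[(E)-3-(trimethylsilyl)acryloyl]chromate | [Li+].[O-]C(/C=C/[Si](C)(C)C)=[Cr](=C=O)(=C=O)(=C=O)(=C=O)=C=O | intermediate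
9 | pentacarbonyl[(E)-1-methoxy-3-(trimethylsilyl)prop-2-en-1-ylidene]chromium | COC(/C=C/[Si](C)(C)C)=[Cr](=C=O)(=C=O)(=C=O)(=C=O)=C=O | intermediate
10 | (3E,5E)-4-methoxy-3-nonadecyl-2,6-bis(trimethylsilyl)hexa-1,3,5-trien-1-one, η4-bound to Cr(CO)3 (SMILES gives the ligand and the Cr(CO)3 fragment) | O=C=C([Si](C)(C)C)/C(CCCCCCCCCCCCCCCCCCC)=C(OC)\C=C\[Si](C)(C)C.O=C=[Cr](=C=O)=C=O | intermediate
11 | 4-methoxy-3-nonadecyl-2,6-bis(trimethylsilyl)cyclohexa-2,4-dien-1-one (racemic at C6, transient) | O=C1C([Si](C)(C)C)=C(CCCCCCCCCCCCCCCCCCC)C(OC)=CC1[Si](C)(C)C | intermediate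
12 | [4-methoxy-3-nonadecyl-2-(trimethylsilyl)phenoxy]trimethylsilane | COc1ccc(O[Si](C)(C)C)c([Si](C)(C)C)c1CCCCCCCCCCCCCCCCCCC | intermediate
13 | 4-methoxy-3-nonadecylphenol | COc1ccc(O)cc1CCCCCCCCCCCCCCCCCCC | intermediate
14 | 2-nonadecylcyclohexa-2,5-diene-1,4-dione | CCCCCCCCCCCCCCCCCCCC1=CC(=O)C=CC1=O | target

Total step count: 4. Longest linear sequence: 3 steps (1 → 4 → 13 → 14, or 5 → 9 → 13 → 14).

Steps most likely to fail

Step 3. The silicon on the ketene carbon may slow the electrocyclisation, so that the dienylketene is diverted (cyclobutenone or furan formation, or a stalled silylketene). Insertion of the internal alkyne may also lose its regiochemical bias and place nonadecyl next to the wrong oxygen-bearing carbon. The fallback moves the chain from the alkyne to the carbene partner: the alkyne becomes the terminal, strongly biased 1 and the carbene complex a β-alkylalkenyl complex that needs no silyl stabilisation. C4–C5 is then still made in the benzannulation, as the bond between the carbene carbon and the alkyne CH. It sets out from 4 (with 1 and 6) and returns at 14. K2CO3 in MeOH/THF should free henicos-1-yne F1. Hydroalumination with i-Bu2AlH in heptane at 50 °C should give diisobutyl[(E)-henicos-1-en-1-yl]alumane F2, iodinated in the same flask (I2, THF, −50 °C) to (E)-1-iodohenicos-1-ene F3. t-BuLi in Et2O at −78 °C should give [(E)-henicos-1-en-1-yl]lithium F4, which adds to 6 to give lithium pentacarbonyl[(E)-docos-2-enoyl]chromate F5. Me3OBF4 should methylate this to pentacarbonyl[(E)-1-methoxydocos-2-en-1-ylidene]chromium F6. Heating F6 with 1 in THF at 50 °C should give 4-methoxy-2-nonadecyl-6-(trimethylsilyl)phenol F7, and TFA should remove the silyl group to give 4-methoxy-2-nonadecylphenol F8. Oxidation of F8 with (NH4)2Ce(NO3)6 should give 14.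

Step 2. The vinyllithium may add in a conjugate sense to the acylchromate already formed, or add incompletely to Cr(CO)6, so that the acylate is methylated as a mixture. The fallback makes the acylchromate by acylation of the pentacarbonylchromate dianion, so that no organolithium meets the chromium species. It sets out from 5 (through 7) and from 6 and returns at 9. 7 is quenched with CO2 and acidified to (E)-3-(trimethylsilyl)prop-2-enoic acid F9, which (COCl)2 with catalytic DMF should convert into (E)-3-(trimethylsilyl)prop-2-enoyl chloride F10. 6 is reduced with potassium graphite KC8 in THF at −78 °C to dipotassium pentacarbonylchromate K2Cr(CO)5 F11. F10 and F11 should give potassium pentacarbonyl[(E)-3-(trimethylsilyl)acryloyl]chromate F12, whose O-methylation with Me3OBF4 gives 9.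

Step 4. The waxy phenol may be oxidised incompletely in the partly aqueous medium, and the phenoxyl radical may couple, or the ring be nitrated, before methanol is lost. The fallback separates ether cleavage from oxidation; it sets out from 13 and returns at 14. BBr3 in CH2Cl2 at −78 to 0 °C should cleave the methyl ether to 2-nonadecylbenzene-1,4-diol F13, which Ag2O (Et2O, Na2SO4, rt) should dehydrogenate to 14 under anhydrous, non-acidic conditions.

Further compounds
F1 | step 3 | henicos-1-yne | CCCCCCCCCCCCCCCCCCCC#C
F2 | step 3 | diisobutyl[(E)-henicos-1-en-1-yl]alumane | CCCCCCCCCCCCCCCCCCC/C=C/[Al](CC(C)C)CC(C)C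
F3 | step 3 | (E)-1-iodohenicos-1-ene | CCCCCCCCCCCCCCCCCCC/C=C/I
F4 | step 3 | [(E)-henicos-1-en-1-yl]lithium | CCCCCCCCCCCCCCCCCCC/C=C/[Li]
F5 | step 3 | lithium pentacarbonyl[(E)-docos-2-enoyl]chromate | [Li+].[O-]C(/C=C/CCCCCCCCCCCCCCCCCCC)=[Cr](=C=O)(=C=O)(=C=O)(=C=O)=C=O
F6 | step 3 | pentacarbonyl[(E)-1-methoxydocos-2-en-1-ylidene]chromium | COC(/C=C/CCCCCCCCCCCCCCCCCCC)=[Cr](=C=O)(=C=O)(=C=O)(=C=O)=C=O
F7 | step 3 | 4-methoxy-2-nonadecyl-6-(trimethylsilyl)phenol | COc1cc(CCCCCCCCCCCCCCCCCCC)c(O)c([Si](C)(C)C)c1
F8 | step 3 | 4-methoxy-2-nonadecylphenol | COc1ccc(O)c(CCCCCCCCCCCCCCCCCCC)c1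
F9 | step 2 | (E)-3-(trimethylsilyl)prop-2-enoic acid | C[Si](C)(C)/C=C/C(=O)O
F10 | step 2 | (E)-3-(trimethylsilyl)prop-2-enoyl chloride | C[Si](C)(C)/C=C/C(=O)Cl
F11 | step 2 | dipotassium pentacarbonylchromate K2Cr(CO)5 | [K+].[K+].O=C=[Cr-2](=C=O)(=C=O)(=C=O)=C=O
F12 | step 2 | potassium pentacarbonyl[(E)-3-(trimethylsilyl)acryloyl]chromate | [K+].[O-]C(/C=C/[Si](C)(C)C)=[Cr](=C=O)(=C=O)(=C=O)(=C=O)=C=O
F13 | step 4 | 2-nonadecylbenzene-1,4-diol | CCCCCCCCCCCCCCCCCCCc1cc(O)ccc1O
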